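**Retrosynthetic overview**
- Target 18 is quercetin 3',4'-bis(hydrogen sulfate). The sulfate esters go on late, onto the ring B catechol freed from methoxymethyl (MOM) ethers; the 3-, 5- and 7-hydroxyls travel as benzyl ethers and are freed by hydrogenolysis.
- Structural feature: in ring C, C3 carries a hydroxyl and C4 a carbonyl. At the 2,3-dihydro level this C3(OH)–C4(=O) pair is an acyloin, so the C3–C4 bond is cut into two formyl groups joined through O1 and C2 (dialdehyde 11).
- Forward, a triazolylidene closes ring C by intramolecular crossed benzoin (11 → 12); iodine then dehydrogenates C2–C3 to the flavonol 13.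
- Dialdehyde 11 comes from the O1–C2 ether bond: ring A salicylaldehyde 2 plus α-bromo arylacetate 8, then LiAlH4 reduction and double oxidation.
- Ring order: rings A and B are bought; ring C is the only ring made.

Key step: step 8

Assumption: the target is drawn as the free bis(hydrogen sulfate); aryl hydrogen sulfates hydrolyse readily as free acids, so the disulfate is carried as its bis(triethylammonium) salt and the acid is liberated only in the last operation, cold. The target is achiral; all chiral intermediates are racemic.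

**Step 1**
Reactants: 1 2,4,6-trihydroxybenzaldehyde
Product: 2 4,6-bis(benzyloxy)-2-hydroxybenzaldehyde
Conditions: BnBr (2.1 equiv), K2CO3 (2.2 equiv), DMF, 0 °C to rt
Reagents that add atoms: benzyl bromide, BrCc1ccccc1
Why: Williamson etherification with two equivalents of benzyl bromide should take the 4-hydroxyl and one ortho hydroxyl, while the remaining ortho hydroxyl, hydrogen-bonded to the formyl oxygen, is the least nucleophilic and stays free.

**Step 2**
Reactants: 3 3,4-dihydroxyphenylacetic acid
Product: 4 methyl 2-(3,4-dihydroxyphenyl)acetate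
Conditions: MeOH, H2SO4 (cat.), reflux
Reagents that add atoms: methanol, CO
Why: Fischer esterification of the carboxylic acid in methanol; the catechol is untouched.

**Step 3**
Reactants: 4 methyl 2-(3,4-dihydroxyphenyl)acetate
Product: 5 methyl 2-[3,4-bis(methoxymethoxy)phenyl]acetate
Conditions: MOMCl (2.5 equiv), i-Pr2NEt (3 equiv), CH2Cl2, 0 °C to rt
Reagents that add atoms: chloromethyl methyl ether, COCCl
Why: O-alkylation of both phenols gives aryl MOM acetals, which tolerate base, hydride, carbene and iodine/pyridine and leave later with mild acid.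

**Step 4**
Reactants: 5 methyl 2-[3,4-bis(methoxymethoxy)phenyl]acetate
Product: 8 methyl 2-bromo-2-[3,4-bis(methoxymethoxy)phenyl]acetate (racemic), via lithium ester enolate 6 (not isolated), via trimethylsilyl ketene acetal 7 (not isolated)
Conditions: LiN(SiMe3)2, THF, −78 °C; Me3SiCl; then NBS, −78 to 0 °C
Reagents that add atoms: N-bromosuccinimide, O=C1CCC(=O)N1Br (bromine of 8); LiN(SiMe3)2, [Li]N([Si](C)(C)C)[Si](C)(C)C (lithium of 6); chlorotrimethylsilane, C[Si](C)(C)Cl (silyl group of 7)
Why: Enolate formation at the benzylic α-carbon, silylation and electrophilic bromination of the silyl ketene acetal should give the racemic α-bromo ester without proton exchange between enolate and product and without bromination of the electron-rich ring.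

**Step 5**
Reactants: 2 4,6-bis(benzyloxy)-2-hydroxybenzaldehyde; 8 methyl 2-bromo-2-[3,4-bis(methoxymethoxy)phenyl]acetate
Product: 9 methyl 2-[3,5-bis(benzyloxy)-2-formylphenoxy]-2-[3,4-bis(methoxymethoxy)phenyl]acetate (racemic)
Conditions: K2CO3, DMF, rt
Reagents that add atoms: none
Why: Williamson ether synthesis (SN2 of the phenoxide on the activated α-bromo ester) forms the O1–C2 bond; the C2 centre is racemic and is lost later, and at room temperature aldol closure to a benzofuran should not compete.

**Step 6**
Reactants: 9 methyl 2-[3,5-bis(benzyloxy)-2-formylphenoxy]-2-[3,4-bis(methoxymethoxy)phenyl]acetate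
Product: 10 2-[3,5-bis(benzyloxy)-2-(hydroxymethyl)phenoxy]-2-[3,4-bis(methoxymethoxy)phenyl]ethan-1-ol (racemic)
Conditions: LiAlH4, THF, 0 °C; basic aqueous work-up
Reagents that add atoms: none
Why: Hydride reduction takes ester and aryl aldehyde together to the two primary alcohols, which avoids any need to distinguish the two carbonyls; ethers and acetals are inert.

**Step 7**
Reactants: 10 2-[3,5-bis(benzyloxy)-2-(hydroxymethyl)phenoxy]-2-[3,4-bis(methoxymethoxy)phenyl]ethan-1-ol
Product: 11 2-{1-[3,4-bis(methoxymethoxy)phenyl]-2-oxoethoxy}-4,6-bis(benzyloxy)benzaldehyde (racemic)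
Conditions: Dess–Martin periodinane (3 equiv), NaHCO3, CH2Cl2, 0 °C to rt; Na2S2O3 work-up; used crude at once
Reagents that add atoms: none
Why: Dess–Martin oxidation of both primary alcohols under bicarbonate buffer should give the dialdehyde without acid-induced ionization of the trialkoxybenzyl alcohol or base-induced enolization of the new α-aryloxy aldehyde.

**Step 8**
Reactants: 11 2-{1-[3,4-bis(methoxymethoxy)phenyl]-2-oxoethoxy}-4,6-bis(benzyloxy)benzaldehyde
Product: 12 5,7-bis(benzyloxy)-2-[3,4-bis(methoxymethoxy)phenyl]-3-hydroxychroman-4-one (racemic, mixture of C2/C3 diastereomers)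
Conditions: 2-(pentafluorophenyl)-6,7-dihydro-5H-pyrrolo[2,1-c][1,2,4]triazol-2-ium tetrafluoroborate (15 mol %), i-Pr2NEt (15 mol %), CH2Cl2 (0.02 M), 0 °C to rt, argon
Reagents that add atoms: none
Why: The triazolylidene freed by the amine adds to a formyl group, a proton shift gives the Breslow enaminol, and this acyl-anion equivalent attacks the second formyl carbon before the carbene is expelled, which forms C3–C4. The closest known reaction type is the carbene-catalysed intramolecular crossed benzoin that closes 3-hydroxychroman-4-ones from aryloxy-tethered carbonyl aldehydes, together with benzoin cyclizations of dialdehydes to cyclic acyloins. Ring C closes in a 6-exo-trig mode, the Breslow carbon (future C4) attacking the aliphatic formyl carbon (future C3). The new C3 stereocentre is set without useful control relative to C2 (cis and trans acyloins, each racemic), which is harmless because C2 and C3 both become sp2 in step 9. The step needs C–C bond formation to outrun loss of the ring A aryloxide from a Breslow intermediate formed on the aliphatic aldehyde and the 5-exo aldol of the C2 enolate, whereas the choice of donor aldehyde is free, since the regioisomeric 4-hydroxychroman-3-one would be oxidized to the same flavonol. In the substrate this rests on the ring A aldehyde having no β-leaving group and on α-branching that slows carbene addition to the aliphatic aldehyde while its α-aryloxy group makes it a strong acceptor held six atoms from the donor carbon, helped by an electron-poor N-pentafluorophenyl carbene and only catalytic weak amine at 0 °C.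

**Step 9**
Reactants: 12 5,7-bis(benzyloxy)-2-[3,4-bis(methoxymethoxy)phenyl]-3-hydroxychroman-4-one
Product: 13 5,7-bis(benzyloxy)-3-hydroxy-2-[3,4-bis(methoxymethoxy)phenyl]-4H-chromen-4-one
Conditions: I2 (1.2 equiv), pyridine, 90 °C; Na2S2O3 work-up
Reagents that add atoms: none
Why: Iodine dehydrogenation: the acyloin enolizes to an enediol that iodine oxidizes to the chroman-3,4-dione, which tautomerizes by C2–H shift to the aromatic 3-hydroxy-4-pyranone, while pyridine traps HI so the MOM acetals survive; both stereocentres disappear here.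

**Step 10**
Reactants: 13 5,7-bis(benzyloxy)-3-hydroxy-2-[3,4-bis(methoxymethoxy)phenyl]-4H-chromen-4-one
Product: 14 3,5,7-tris(benzyloxy)-2-[3,4-bis(methoxymethoxy)phenyl]-4H-chromen-4-one
Conditions: BnBr (1.3 equiv), K2CO3, DMF, rt to 50 °C
Reagents that add atoms: benzyl bromide, BrCc1ccccc1
Why: Williamson O-benzylation of the enolic 3-hydroxyl, so that only the ring B oxygens can be freed for sulfation.

**Step 11**
Reactants: 14 3,5,7-tris(benzyloxy)-2-[3,4-bis(methoxymethoxy)phenyl]-4H-chromen-4-one
Product: 15 3,5,7-tris(benzyloxy)-2-(3,4-dihydroxyphenyl)-4H-chromen-4-one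
Conditions: HCl (2 M), MeOH–THF, 50 °C
Reagents that add atoms: none
Why: Acid-catalysed acetal methanolysis removes both MOM groups; benzyl ethers are stable to methanolic HCl.

**Step 12**
Reactants: 15 3,5,7-tris(benzyloxy)-2-(3,4-dihydroxyphenyl)-4H-chromen-4-one
Product: 16 bis(triethylammonium) 4-[3,5,7-tris(benzyloxy)-4-oxo-4H-chromen-2-yl]-1,2-phenylene bis(sulfate)
Conditions: SO3·NEt3 (8 equiv), DMF, 60 °C; silica, CH2Cl2–MeOH–Et3N
Reagents that add atoms: sulfur trioxide–triethylamine complex, CC[N+](CC)(CC)S(=O)(=O)[O-]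
Why: O-sulfation of phenols with an amine–sulfur trioxide complex; the two catechol hydroxyls are the only free hydroxyls, and excess reagent with heating should push the second, slower sulfation.

**Step 13**
Reactants: 16 bis(triethylammonium) 4-[3,5,7-tris(benzyloxy)-4-oxo-4H-chromen-2-yl]-1,2-phenylene bis(sulfate)
Product: 18 4-(3,5,7-trihydroxy-4-oxo-4H-chromen-2-yl)-1,2-phenylene bis(hydrogen sulfate) (quercetin 3',4'-bis(hydrogen sulfate)), via bis(triethylammonium) quercetin 3',4'-disulfate 17 (not isolated)
Conditions: H2 (1 atm), Pd(OH)2/C, THF–MeOH–H2O, rt; filter; sulfonic acid cation-exchange resin (H+ form), H2O, 0 °C; freeze-dry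
Reagents that add atoms: none
Why: Catalytic hydrogenolysis cleaves the three benzyl aryl ethers while aryl sulfate monoester salts and the flavonol core are inert, and cold proton exchange on the resin then gives the free acid.

**Compound list**
1 | 2,4,6-trihydroxybenzaldehyde | O=Cc1c(O)cc(O)cc1O | starting material
2 | 4,6-bis(benzyloxy)-2-hydroxybenzaldehyde | O=Cc1c(O)cc(OCc2ccccc2)cc1OCc1ccccc1 | intermediate
3 | 3,4-dihydroxyphenylacetic acid | OC(=O)Cc1ccc(O)c(O)c1 | starting material
4 | methyl 2-(3,4-dihydroxyphenyl)acetate | COC(=O)Cc1ccc(O)c(O)c1 | intermediate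
5 | methyl 2-[3,4-bis(methoxymethoxy)phenyl]acetate | COC(=O)Cc1ccc(OCOC)c(OCOC)c1 | intermediate
6 | lithium enolate of 5 (not isolated) | COC(=Cc1ccc(OCOC)c(OCOC)c1)O[Li] | intermediate
7 | trimethylsilyl ketene acetal of 5 (not isolated, E/Z mixture) | COC(=Cc1ccc(OCOC)c(OCOC)c1)O[Si](C)(C)C | intermediate
8 | methyl 2-bromo-2-[3,4-bis(methoxymethoxy)phenyl]acetate (racemic) | COC(=O)C(Br)c1ccc(OCOC)c(OCOC)c1 | intermediate
9 | methyl 2-[3,5-bis(benzyloxy)-2-formylphenoxy]-2-[3,4-bis(methoxymethoxy)phenyl]acetate (racemic) | COC(=O)C(Oc1cc(OCc2ccccc2)cc(OCc2ccccc2)c1C=O)c1ccc(OCOC)c(OCOC)c1 | intermediate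
10 | 2-[3,5-bis(benzyloxy)-2-(hydroxymethyl)phenoxy]-2-[3,4-bis(methoxymethoxy)phenyl]ethan-1-ol (racemic) | OCC(Oc1cc(OCc2ccccc2)cc(OCc2ccccc2)c1CO)c1ccc(OCOC)c(OCOC)c1 | intermediate
11 | 2-{1-[3,4-bis(methoxymethoxy)phenyl]-2-oxoethoxy}-4,6-bis(benzyloxy)benzaldehyde (racemic) | O=CC(Oc1cc(OCc2ccccc2)cc(OCc2ccccc2)c1C=O)c1ccc(OCOC)c(OCOC)c1 | intermediate
12 | 5,7-bis(benzyloxy)-2-[3,4-bis(methoxymethoxy)phenyl]-3-hydroxychroman-4-one (racemic, diastereomer mixture) | O=C1c2c(OCc3ccccc3)cc(OCc3ccccc3)cc2OC(c2ccc(OCOC)c(OCOC)c2)C1O | intermediate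
13 | 5,7-bis(benzyloxy)-3-hydroxy-2-[3,4-bis(methoxymethoxy)phenyl]-4H-chromen-4-one | O=c1c(O)c(-c2ccc(OCOC)c(OCOC)c2)oc2cc(OCc3ccccc3)cc(OCc3ccccc3)c12 | intermediate
14 | 3,5,7-tris(benzyloxy)-2-[3,4-bis(methoxymethoxy)phenyl]-4H-chromen-4-one | O=c1c(OCc2ccccc2)c(-c2ccc(OCOC)c(OCOC)c2)oc2cc(OCc3ccccc3)cc(OCc3ccccc3)c12 | intermediate
15 | 3,5,7-tris(benzyloxy)-2-(3,4-dihydroxyphenyl)-4H-chromen-4-one | O=c1c(OCc2ccccc2)c(-c2ccc(O)c(O)c2)oc2cc(OCc3ccccc3)cc(OCc3ccccc3)c12 | intermediate
16 | bis(triethylammonium) 4-[3,5,7-tris(benzyloxy)-4-oxo-4H-chromen-2-yl]-1,2-phenylene bis(sulfate) | CC[NH+](CC)CC.CC[NH+](CC)CC.O=c1c(OCc2ccccc2)c(-c2ccc(OS(=O)(=O)[O-])c(OS(=O)(=O)[O-])c2)oc2cc(OCc3ccccc3)cc(OCc3ccccc3)c12 | intermediate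
17 | bis(triethylammonium) 4-(3,5,7-trihydroxy-4-oxo-4H-chromen-2-yl)-1,2-phenylene bis(sulfate) (not isolated) | CC[NH+](CC)CC.CC[NH+](CC)CC.O=c1c(O)c(-c2ccc(OS(=O)(=O)[O-])c(OS(=O)(=O)[O-])c2)oc2cc(O)cc(O)c12 | intermediate
18 | 4-(3,5,7-trihydroxy-4-oxo-4H-chromen-2-yl)-1,2-phenylene bis(hydrogen sulfate) | O=c1c(O)c(-c2ccc(OS(=O)(=O)O)c(OS(=O)(=O)O)c2)oc2cc(O)cc(O)c12 | target

**Step count**
Total: 13 steps. Longest linear sequence: 12 steps (steps 2 to 13, from 3,4-dihydroxyphenylacetic acid).

**Steps most likely to fail**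

1. Step 8 (carbene benzoin). The carbene may engage the aliphatic aldehyde first, and the resulting enaminol may expel the ring A aryloxide, ending in redox esterification. The amine may also enolize C2 and trigger 5-exo aldol closure, or the hindered, electron-rich aryl aldehyde may fail to turn over. The fallback sets out from 11 and replaces umpolung by reductive coupling. SmI2 (2.5 equiv) with t-BuOH in THF at −78 °C should close ring C by ketyl–carbonyl pinacol cyclization to 5,7-bis(benzyloxy)-2-[3,4-bis(methoxymethoxy)phenyl]chromane-3,4-diol F1. 2-Iodoxybenzoic acid in DMSO at rt should then oxidize both carbinols without glycol cleavage to the 3,4-dione, whose enol is flavonol 13. The route is rejoined at 13.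

2. Step 7 (double oxidation). The first aldehyde formed may be captured by the remaining alcohol as a lactol and over-oxidized, the trialkoxybenzyl alcohol may ionize under the acetic acid released, or the dialdehyde may enolize and cyclize on work-up. The fallback sets out from 10 and separates the two oxidations. MnO2 in CH2Cl2 should oxidize only the benzylic alcohol to 2-[3,5-bis(benzyloxy)-2-formylphenoxy]-2-[3,4-bis(methoxymethoxy)phenyl]ethan-1-ol F2. Parikh–Doering oxidation (SO3·pyridine, DMSO, i-Pr2NEt, CH2Cl2, −10 °C) should then give 11, where the route is rejoined.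

3. Step 12 (bis-sulfation). The first sulfate anion deactivates the neighbouring hydroxyl, so sulfation may stall at mono-sulfates, and sulfate may be lost by hydrolysis during purification. The fallback sets out from 15 and uses protected sulfate diesters. 2,2,2-Trichloroethyl chlorosulfate with Et3N and DMAP in THF should give the neutral, chromatographable 4-[3,5,7-tris(benzyloxy)-4-oxo-4H-chromen-2-yl]-1,2-phenylene bis(2,2,2-trichloroethyl) bis(sulfate) F3. Zn dust and HCO2NH4 in MeOH should then cleave the trichloroethyl groups reductively to bis(ammonium) 4-[3,5,7-tris(benzyloxy)-4-oxo-4H-chromen-2-yl]-1,2-phenylene bis(sulfate) F4. Repeated co-evaporation with Et3N drives off ammonia and gives 16, where the route is rejoined.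

**Further compounds**
F1 | step 8 | 5,7-bis(benzyloxy)-2-[3,4-bis(methoxymethoxy)phenyl]chromane-3,4-diol (racemic, diastereomer mixture) | OC1c2c(OCc3ccccc3)cc(OCc3ccccc3)cc2OC(c2ccc(OCOC)c(OCOC)c2)C1O
F2 | step 7 | 2-[3,5-bis(benzyloxy)-2-formylphenoxy]-2-[3,4-bis(methoxymethoxy)phenyl]ethan-1-ol (racemic) | OCC(Oc1cc(OCc2ccccc2)cc(OCc2ccccc2)c1C=O)c1ccc(OCOC)c(OCOC)c1
F3 | step 12 | 4-[3,5,7-tris(benzyloxy)-4-oxo-4H-chromen-2-yl]-1,2-phenylene bis(2,2,2-trichloroethyl) bis(sulfate) | O=c1c(OCc2ccccc2)c(-c2ccc(OS(=O)(=O)OCC(Cl)(Cl)Cl)c(OS(=O)(=O)OCC(Cl)(Cl)Cl)c2)oc2cc(OCc3ccccc3)cc(OCc3ccccc3)c12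
F4 | step 12 | bis(ammonium) 4-[3,5,7-tris(benzyloxy)-4-oxo-4H-chromen-2-yl]-1,2-phenylene bis(sulfate) | [NH4+].[NH4+].O=c1c(OCc2ccccc2)c(-c2ccc(OS(=O)(=O)[O-])c(OS(=O)(=O)[O-])c2)oc2cc(OCc3ccccc3)cc(OCc3ccccc3)c12
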